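**Retrosynthetic overview**
1. Target 24 ← 23 (hydrogenolysis of nine benzyl ethers) ← 21 (double galloylation of the C5 and C4' phenols) ← 20 (desilylation). O5 and O4' carry silyl groups from the start; every other oxygen is benzylated.
2. Feature used: O1 of ring C is an aryl alkyl ether oxygen between C8a of ring A and the benzylic stereocentre C2. Cutting O1–C8a, not O1–C2, gives an open-chain C2 alcohol and a C8a bromide, so ring closure touches neither C2 nor C3.
3. Ring C is the only ring formed (rings A and B are bought arenes): 20 ← anti (1R,2S) bromo alcohol 19 by palladium-catalysed intramolecular aryl etherification.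
4. 19 ← alpha-benzyloxy ketone 18 (zinc-chelate reduction sets future C2) ← Weinreb amide 12 + ring-B Grignard reagent from 15; 12 ← Evans alkylation of glycolate imide 9 with ring-A benzylic bromide 7 (sets future C3).
5. 7 ← 5-bromoresorcinol 1 by formylation; the chelated hydroxyl becomes O5 (silyl) and the para hydroxyl O7 (benzyl).

Key step: step 13

Remark: the target is the (2R,3S) isomer encoded in the SMILES; compounds 1, 8, 13 and 22 and benzyloxyacetyl chloride are assumed purchasable.

**Step 1**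
Reactants: 1 5-bromobenzene-1,3-diol
Product: 3 2-bromo-4,6-dihydroxybenzaldehyde, via aryl iminium chloride 2 (not isolated)
Conditions: POCl3, DMF, MeCN, −15 → 25 °C; then H2O, 50 °C
Reagents that add atoms: N,N-dimethylformamide, CN(C)C=O; water, O
Why: Vilsmeier–Haack formylation, in which, as with resorcinol and orcinol, the chloroiminium electrophile should attack para to one hydroxyl rather than between the two, and hydrolysis of iminium salt 2 gives the aldehyde with one hydroxyl hydrogen-bonded to the formyl group (future O5) and the other para to it (future O7).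

**Step 2**
Reactants: 3 2-bromo-4,6-dihydroxybenzaldehyde
Product: 4 4-(benzyloxy)-2-bromo-6-hydroxybenzaldehyde
Conditions: BnBr (1.05 equiv), NaHCO3, KI (cat.), MeCN, 80 °C
Reagents that add atoms: benzyl bromide, BrCc1ccccc1
Why: Williamson etherification with a weak base, which should alkylate only the more acidic para hydroxyl because the ortho hydroxyl is tied up in a hydrogen bond to the aldehyde.

**Step 3**
Reactants: 4 4-(benzyloxy)-2-bromo-6-hydroxybenzaldehyde
Product: 5 4-(benzyloxy)-2-bromo-6-[(triisopropylsilyl)oxy]benzaldehyde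
Conditions: TIPSOTf, 2,6-lutidine, CH2Cl2, 0 °C
Reagents that add atoms: triisopropylsilyl trifluoromethanesulfonate, CC(C)[Si](C(C)C)(C(C)C)OS(=O)(=O)C(F)(F)F
Why: O-silylation of the chelated phenol with the reactive silyl triflate and a hindered pyridine base, marking the future O5 with a group orthogonal to benzyl.

**Step 4**
Reactants: 5 4-(benzyloxy)-2-bromo-6-[(triisopropylsilyl)oxy]benzaldehyde
Product: 6 {4-(benzyloxy)-2-bromo-6-[(triisopropylsilyl)oxy]phenyl}methanol
Conditions: NaBH4, THF/MeOH, 0 °C; aq. NH4Cl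
Reagents that add atoms: none
Why: Borohydride reduction of the aldehyde to the benzylic alcohol, with aryl bromide, benzyl ether and aryl silyl ether inert and the low temperature and mild quench guarding against phenol-to-alkoxide silyl migration.

**Step 5**
Reactants: 6 {4-(benzyloxy)-2-bromo-6-[(triisopropylsilyl)oxy]phenyl}methanol
Product: 7 [5-(benzyloxy)-3-bromo-2-(bromomethyl)phenoxy]triisopropylsilane
Conditions: CBr4, PPh3, CH2Cl2, 0 °C; used without storage
Reagents that add atoms: carbon tetrabromide, BrC(Br)(Br)Br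
Why: Appel bromination converts the benzylic alcohol into the bromide under neutral conditions, avoiding acid that could ionise this electron-rich benzylic position.

**Step 6**
Reactants: 8 (R)-4-benzyloxazolidin-2-one
Product: 9 (R)-4-benzyl-3-[2-(benzyloxy)acetyl]oxazolidin-2-one
Conditions: BnOCH2COCl, Et3N, DMAP (cat.), CH2Cl2, 0 → 25 °C
Reagents that add atoms: benzyloxyacetyl chloride, O=C(Cl)COCc1ccccc1
Why: N-acylation of the oxazolidinone with the acid chloride under amine base and DMAP catalysis gives the Evans glycolate imide without involving the auxiliary stereocentre.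

**Step 7**
Reactants: 7 [5-(benzyloxy)-3-bromo-2-(bromomethyl)phenoxy]triisopropylsilane; 9 (R)-4-benzyl-3-[2-(benzyloxy)acetyl]oxazolidin-2-one
Product: 11 (R)-4-benzyl-3-[(S)-2-(benzyloxy)-3-{4-(benzyloxy)-2-bromo-6-[(triisopropylsilyl)oxy]phenyl}propanoyl]oxazolidin-2-one, via sodium Z-enolate 10 (not isolated)
Conditions: 9 (1.5 equiv), NaN(SiMe3)2, THF, −78 °C; then 7, −78 → −30 °C
Reagents that add atoms: none
Why: Evans asymmetric alkylation, in which the chelated sodium Z-enolate 10 is alkylated by the activated benzylic bromide on the face away from the C4 benzyl group of the (R) auxiliary, setting the (S) configuration of the benzyloxy-bearing carbon (future C3); the cheap imide is used in excess.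

**Step 8**
Reactants: 11 (R)-4-benzyl-3-[(S)-2-(benzyloxy)-3-{4-(benzyloxy)-2-bromo-6-[(triisopropylsilyl)oxy]phenyl}propanoyl]oxazolidin-2-one
Product: 12 (S)-2-(benzyloxy)-3-{4-(benzyloxy)-2-bromo-6-[(triisopropylsilyl)oxy]phenyl}-N-methoxy-N-methylpropanamide
Conditions: MeONHMe·HCl, AlMe3, CH2Cl2, −10 → 0 °C; then aq. HCl (0.5 M), 0 °C
Reagents that add atoms: N,O-dimethylhydroxylamine hydrochloride, CNOC.Cl
Why: Weinreb transamination with the aluminium amide formed from AlMe3 and the amine salt cleaves the exocyclic imide carbonyl, activated by the alpha-benzyloxy group, under non-basic conditions that should leave the alpha stereocentre and the aryl silyl ether untouched and release auxiliary 8.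

**Step 9**
Reactants: 13 2-(benzyloxy)phenol
Product: 14 2-(benzyloxy)-4-bromophenol
Conditions: NBS, MeCN, −20 → 0 °C
Reagents that add atoms: N-bromosuccinimide, O=C1CCC(=O)N1Br
Why: Electrophilic aromatic bromination directed para to the free hydroxyl, the stronger donor, which places bromine para to the future O4' and meta to the future O3'.

**Step 10**
Reactants: 14 2-(benzyloxy)-4-bromophenol
Product: 15 [2-(benzyloxy)-4-bromophenoxy]triisopropylsilane
Conditions: TIPSCl, imidazole, DMF, 25 °C
Reagents that add atoms: chlorotriisopropylsilane, CC(C)[Si](Cl)(C(C)C)C(C)C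
Why: Imidazole-promoted O-silylation of the phenol marks the future O4' with the same fluoride-labile group as O5.

**Step 11**
Reactants: 12 (S)-2-(benzyloxy)-3-{4-(benzyloxy)-2-bromo-6-[(triisopropylsilyl)oxy]phenyl}-N-methoxy-N-methylpropanamide; 15 [2-(benzyloxy)-4-bromophenoxy]triisopropylsilane
Product: 18 (S)-2-(benzyloxy)-1-{3-(benzyloxy)-4-[(triisopropylsilyl)oxy]phenyl}-3-{4-(benzyloxy)-2-bromo-6-[(triisopropylsilyl)oxy]phenyl}propan-1-one, via arylmagnesium bromide 16 (not isolated), via magnesium hemiaminal alkoxide 17 (not isolated)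
Conditions: 15, Mg turnings, THF, 45 °C; then 12, THF, −10 → 0 °C; aq. NH4Cl
Reagents that add atoms: none
Why: Weinreb ketone synthesis, in which Grignard reagent 16 adds once to the amide to give chelated adduct 17, which neither takes up a second equivalent nor enolises and collapses to the ketone only on quench, so the alpha stereocentre is kept; the aryl bromide of 12 should not exchange with an arylmagnesium halide at this temperature.

**Step 12**
Reactants: 18 (S)-2-(benzyloxy)-1-{3-(benzyloxy)-4-[(triisopropylsilyl)oxy]phenyl}-3-{4-(benzyloxy)-2-bromo-6-[(triisopropylsilyl)oxy]phenyl}propan-1-one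
Product: 19 (1R,2S)-2-(benzyloxy)-1-{3-(benzyloxy)-4-[(triisopropylsilyl)oxy]phenyl}-3-{4-(benzyloxy)-2-bromo-6-[(triisopropylsilyl)oxy]phenyl}propan-1-ol
Conditions: Zn(BH4)2, Et2O, −20 → 0 °C
Reagents that add atoms: none
Why: Chelation-controlled (Cram-chelate) hydride reduction, in which zinc bridges the carbonyl and alpha-benzyloxy oxygens in a five-membered chelate and hydride arrives on the face anti to the CH2Ar substituent, setting the new carbinol centre (future C2) as R and giving the anti (1R,2S) monobenzyl ether.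

**Step 13**
Reactants: 19 (1R,2S)-2-(benzyloxy)-1-{3-(benzyloxy)-4-[(triisopropylsilyl)oxy]phenyl}-3-{4-(benzyloxy)-2-bromo-6-[(triisopropylsilyl)oxy]phenyl}propan-1-ol
Product: 20 (2R,3S)-3,7-bis(benzyloxy)-2-{3-(benzyloxy)-4-[(triisopropylsilyl)oxy]phenyl}-5-[(triisopropylsilyl)oxy]chromane (catechin 3,7,3'-tribenzyl ether 5,4'-bis(triisopropylsilyl) ether)
Conditions: Pd(OAc)2 (5 mol %), 2-(di-tert-butylphosphino)-1,1'-binaphthyl (6 mol %), Cs2CO3, toluene, 80 °C
Reagents that add atoms: none
Why: Zerovalent palladium formed from Pd(OAc)2 and the phosphine adds oxidatively to the C8a–Br bond, Cs2CO3 turns the C2 hydroxyl into the alkoxide that displaces bromide on divalent palladium to give a seven-membered aryl(alkoxo)palladium ring, and C–O reductive elimination forms O1–C8a; the closest known reaction is the Buchwald-type intramolecular etherification of aryl bromides by secondary alcohols to chromans. Ring C closes as a six-membered ring by O-arylation at the ring-A carbon, and no other ring size is possible because O3 is already benzylated. No stereocentre is created and neither C2 nor C3 makes or breaks a bond, so the anti (1R,2S) arrangement of 19 should become the trans (2R,3S) arrangement of 20 with retention. The selectivity needed is reductive elimination over beta-hydride elimination of the benzylic alkoxide (which would return ketone 18 and debrominated arene); the bulky, electron-rich di-tert-butylbinaphthylphosphine favours the former, and the bromide has only one ortho substituent so oxidative addition is not blocked. The aryl silyl ethers are remote from the reacting atoms and should survive anhydrous Cs2CO3 in toluene.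

**Step 14**
Reactants: 20 catechin 3,7,3'-tribenzyl ether 5,4'-bis(triisopropylsilyl) ether
Product: 21 (2R,3S)-3,7-bis(benzyloxy)-2-[3-(benzyloxy)-4-hydroxyphenyl]chroman-5-ol (3,7,3'-tri-O-benzylcatechin)
Conditions: Bu4NF, AcOH, THF, 0 °C
Reagents that add atoms: none
Why: Fluoride cleavage of the two aryl silyl ethers leaves the benzyl ethers untouched, and the acetic acid buffer protonates the phenoxides at once so the 4'-phenoxide cannot open ring C through a quinone methide and scramble C2.

**Step 15**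
Reactants: 21 3,7,3'-tri-O-benzylcatechin; 22 3,4,5-tris(benzyloxy)benzoic acid
Product: 23 3,7,3'-tri-O-benzylcatechin 5,4'-bis[3,4,5-tris(benzyloxy)benzoate]
Conditions: 22 (2.4 equiv), EDC·HCl, DMAP, CH2Cl2, 25 °C
Reagents that add atoms: none
Why: Steglich esterification, in which DMAP transfers the carbodiimide-activated acid to the only two free hydroxyls, the phenols at C5 and C4', since O3, O7 and O3' are benzylated.

**Step 16**
Reactants: 23 3,7,3'-tri-O-benzylcatechin 5,4'-bis[3,4,5-tris(benzyloxy)benzoate]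
Product: 24 catechin 5,4'-di-O-gallate
Conditions: H2 (1 atm), Pd(OH)2/C, THF/EtOAc, 25 °C
Reagents that add atoms: none
Why: Catalytic hydrogenolysis over Pd(OH)2/C should cleave all nine benzyl ethers (O3, O7, O3' and six on the galloyl groups) while the aryl esters and the C2–O1 bond remain, and the neutral aprotic medium is chosen to keep the 4'-galloyl group from migrating to the freed 3'-hydroxyl.

**Compound list**
1 | 5-bromobenzene-1,3-diol | Oc1cc(O)cc(Br)c1 | starting material
2 | N-[(2-bromo-4,6-dihydroxyphenyl)methylidene]-N-methylmethanaminium chloride | C[N+](C)=Cc1c(Br)cc(O)cc1O.[Cl-] | intermediate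
3 | 2-bromo-4,6-dihydroxybenzaldehyde | O=Cc1c(Br)cc(O)cc1O | intermediate
4 | 4-(benzyloxy)-2-bromo-6-hydroxybenzaldehyde | O=Cc1c(Br)cc(OCc2ccccc2)cc1O | intermediate
5 | 4-(benzyloxy)-2-bromo-6-[(triisopropylsilyl)oxy]benzaldehyde | O=Cc1c(Br)cc(OCc2ccccc2)cc1O[Si](C(C)C)(C(C)C)C(C)C | intermediate
6 | {4-(benzyloxy)-2-bromo-6-[(triisopropylsilyl)oxy]phenyl}methanol | OCc1c(Br)cc(OCc2ccccc2)cc1O[Si](C(C)C)(C(C)C)C(C)C | intermediate
7 | [5-(benzyloxy)-3-bromo-2-(bromomethyl)phenoxy]triisopropylsilane | BrCc1c(Br)cc(OCc2ccccc2)cc1O[Si](C(C)C)(C(C)C)C(C)C | intermediate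
8 | (R)-4-benzyloxazolidin-2-one | O=C1N[C@H](Cc2ccccc2)CO1 | starting material
9 | (R)-4-benzyl-3-[2-(benzyloxy)acetyl]oxazolidin-2-one | O=C(COCc1ccccc1)N1C(=O)OC[C@H]1Cc1ccccc1 | intermediate
10 | sodium (Z)-enolate of imide 9 | [Na+].[O-]/C(=C\OCc1ccccc1)N1C(=O)OC[C@H]1Cc1ccccc1 | intermediate
11 | (R)-4-benzyl-3-[(S)-2-(benzyloxy)-3-{4-(benzyloxy)-2-bromo-6-[(triisopropylsilyl)oxy]phenyl}propanoyl]oxazolidin-2-one | O=C([C@@H](OCc1ccccc1)Cc1c(Br)cc(OCc2ccccc2)cc1O[Si](C(C)C)(C(C)C)C(C)C)N1C(=O)OC[C@H]1Cc1ccccc1 | intermediate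
12 | (S)-2-(benzyloxy)-3-{4-(benzyloxy)-2-bromo-6-[(triisopropylsilyl)oxy]phenyl}-N-methoxy-N-methylpropanamide | CON(C)C(=O)[C@@H](OCc1ccccc1)Cc1c(Br)cc(OCc2ccccc2)cc1O[Si](C(C)C)(C(C)C)C(C)C | intermediate
13 | 2-(benzyloxy)phenol | Oc1ccccc1OCc1ccccc1 | starting material
14 | 2-(benzyloxy)-4-bromophenol | Oc1ccc(Br)cc1OCc1ccccc1 | intermediate
15 | [2-(benzyloxy)-4-bromophenoxy]triisopropylsilane | CC(C)[Si](C(C)C)(C(C)C)Oc1ccc(Br)cc1OCc1ccccc1 | intermediate
16 | {3-(benzyloxy)-4-[(triisopropylsilyl)oxy]phenyl}magnesium bromide | CC(C)[Si](C(C)C)(C(C)C)Oc1ccc([Mg]Br)cc1OCc1ccccc1 | intermediate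
17 | bromomagnesium alkoxide of the tetrahedral adduct of 16 and 12 (hemiaminal carbon configuration undefined, alpha carbon S) | CON(C)C([O-])(c1ccc(O[Si](C(C)C)(C(C)C)C(C)C)c(OCc2ccccc2)c1)[C@@H](OCc1ccccc1)Cc1c(Br)cc(OCc2ccccc2)cc1O[Si](C(C)C)(C(C)C)C(C)C.[Mg+2].[Br-] | intermediate
18 | (S)-2-(benzyloxy)-1-{3-(benzyloxy)-4-[(triisopropylsilyl)oxy]phenyl}-3-{4-(benzyloxy)-2-bromo-6-[(triisopropylsilyl)oxy]phenyl}propan-1-one | CC(C)[Si](C(C)C)(C(C)C)Oc1ccc(C(=O)[C@@H](OCc2ccccc2)Cc2c(Br)cc(OCc3ccccc3)cc2O[Si](C(C)C)(C(C)C)C(C)C)cc1OCc1ccccc1 | intermediate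
19 | (1R,2S)-2-(benzyloxy)-1-{3-(benzyloxy)-4-[(triisopropylsilyl)oxy]phenyl}-3-{4-(benzyloxy)-2-bromo-6-[(triisopropylsilyl)oxy]phenyl}propan-1-ol | CC(C)[Si](C(C)C)(C(C)C)Oc1ccc([C@@H](O)[C@@H](OCc2ccccc2)Cc2c(Br)cc(OCc3ccccc3)cc2O[Si](C(C)C)(C(C)C)C(C)C)cc1OCc1ccccc1 | intermediate
20 | (2R,3S)-catechin 3,7,3'-tribenzyl ether 5,4'-bis(triisopropylsilyl) ether | CC(C)[Si](C(C)C)(C(C)C)Oc1ccc([C@H]2Oc3cc(OCc4ccccc4)cc(O[Si](C(C)C)(C(C)C)C(C)C)c3C[C@@H]2OCc2ccccc2)cc1OCc1ccccc1 | intermediate
21 | (2R,3S)-3,7-bis(benzyloxy)-2-[3-(benzyloxy)-4-hydroxyphenyl]chroman-5-ol (3,7,3'-tri-O-benzylcatechin) | Oc1ccc([C@H]2Oc3cc(OCc4ccccc4)cc(O)c3C[C@@H]2OCc2ccccc2)cc1OCc1ccccc1 | intermediate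
22 | 3,4,5-tris(benzyloxy)benzoic acid | O=C(O)c1cc(OCc2ccccc2)c(OCc2ccccc2)c(OCc2ccccc2)c1 | starting material
23 | (2R,3S)-3,7,3'-tri-O-benzylcatechin 5,4'-bis[3,4,5-tris(benzyloxy)benzoate] | O=C(Oc1ccc([C@H]2Oc3cc(OCc4ccccc4)cc(OC(=O)c4cc(OCc5ccccc5)c(OCc5ccccc5)c(OCc5ccccc5)c4)c3C[C@@H]2OCc2ccccc2)cc1OCc1ccccc1)c1cc(OCc2ccccc2)c(OCc2ccccc2)c(OCc2ccccc2)c1 | intermediate
24 | catechin 5,4'-di-O-gallate, (2R,3S) | O=C(Oc1ccc([C@H]2Oc3cc(O)cc(OC(=O)c4cc(O)c(O)c(O)c4)c3C[C@@H]2O)cc1O)c1cc(O)c(O)c(O)c1 | target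

**Step count**
Total: 16 steps. Longest linear sequence: 13 steps (steps 1–5, 7, 8, 11–16).

**Steps most likely to fail**

Step 13. Beta-hydride elimination from the palladium alkoxide may outrun C–O reductive elimination at this hindered secondary benzylic alkoxide, leading to oxidation of the carbinol and loss of the bromine. Fallback: the ring is closed at C2 instead of C8a. It sets out from 19. Miyaura borylation of the C8a bromide (B2pin2, PdCl2(dppf), KOAc, dioxane, 80 °C) should give the aryl pinacol boronate F1. Oxidation with NaBO3·4H2O in THF/H2O should give the phenol F2. Acid-promoted cyclodehydration (catalytic camphorsulfonic acid, CH2Cl2, 0 °C) would then pass through the benzylic cation stabilised by ring B and be captured by the C8a hydroxyl. This is expected to favour the 2,3-trans isomer, with C3 untouched and the cis isomer removed by chromatography. The fallback returns to the route at 20.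

Step 7. SN2 displacement at the doubly ortho-substituted benzylic carbon may be slower than decomposition of the glycolate enolate, and the electron-rich bromide may degrade before it reacts. Fallback: the C–C bond is made by an aldol reaction and the benzylic oxygen is removed afterwards. It sets out from aldehyde 5. The enantiomeric imide, (S)-4-benzyl-3-[2-(benzyloxy)acetyl]oxazolidin-2-one F3, is made from (S)-4-benzyloxazolidin-2-one as in step 6; it is needed because the boron aldol has the opposite facial sense to the chelated alkylation. An Evans syn aldol reaction of F3 with 5 (Bu2BOTf, Et3N, CH2Cl2, −78 → 0 °C) should give the syn adduct F4. Ionic deoxygenation of the activated benzylic hydroxyl (Et3SiH, CF3CO2H, CH2Cl2, 0 °C) should give the imide F5, the auxiliary epimer of 11. Transamination as in step 8 returns to the route at 12.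

Step 1. Formylation may occur between the two hydroxyls instead of next to bromine, or stop at O-formylation, giving poor regioselectivity. Fallback: the regiochemistry is fixed on the bis-ether and the chelated oxygen is freed afterwards. It sets out from 1. Double benzylation (BnBr, K2CO3, DMF) should give 1,3-bis(benzyloxy)-5-bromobenzene F6. Vilsmeier–Haack formylation, where the position between two benzyloxy groups is shielded, should give 2,4-bis(benzyloxy)-6-bromobenzaldehyde F7. Chelation-assisted removal of the benzyl group ortho to the aldehyde (MgBr2·OEt2, toluene/Et2O, 60 °C) returns to the route at 4.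

**Further compounds**
F1 | step 13 | (1R,2S)-2-(benzyloxy)-1-{3-(benzyloxy)-4-[(triisopropylsilyl)oxy]phenyl}-3-{4-(benzyloxy)-2-(4,4,5,5-tetramethyl-1,3,2-dioxaborolan-2-yl)-6-[(triisopropylsilyl)oxy]phenyl}propan-1-ol | CC(C)[Si](C(C)C)(C(C)C)Oc1ccc([C@@H](O)[C@@H](OCc2ccccc2)Cc2c(B3OC(C)(C)C(C)(C)O3)cc(OCc3ccccc3)cc2O[Si](C(C)C)(C(C)C)C(C)C)cc1OCc1ccccc1
F2 | step 13 | (1R,2S)-2-(benzyloxy)-1-{3-(benzyloxy)-4-[(triisopropylsilyl)oxy]phenyl}-3-{4-(benzyloxy)-2-hydroxy-6-[(triisopropylsilyl)oxy]phenyl}propan-1-ol | CC(C)[Si](C(C)C)(C(C)C)Oc1ccc([C@@H](O)[C@@H](OCc2ccccc2)Cc2c(O)cc(OCc3ccccc3)cc2O[Si](C(C)C)(C(C)C)C(C)C)cc1OCc1ccccc1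
F3 | step 7 | (S)-4-benzyl-3-[2-(benzyloxy)acetyl]oxazolidin-2-one | O=C(COCc1ccccc1)N1C(=O)OC[C@@H]1Cc1ccccc1
F4 | step 7 | (S)-4-benzyl-3-[(2S,3R)-2-(benzyloxy)-3-{4-(benzyloxy)-2-bromo-6-[(triisopropylsilyl)oxy]phenyl}-3-hydroxypropanoyl]oxazolidin-2-one | O=C([C@@H](OCc1ccccc1)[C@H](O)c1c(Br)cc(OCc2ccccc2)cc1O[Si](C(C)C)(C(C)C)C(C)C)N1C(=O)OC[C@@H]1Cc1ccccc1
F5 | step 7 | (S)-4-benzyl-3-[(S)-2-(benzyloxy)-3-{4-(benzyloxy)-2-bromo-6-[(triisopropylsilyl)oxy]phenyl}propanoyl]oxazolidin-2-one | O=C([C@@H](OCc1ccccc1)Cc1c(Br)cc(OCc2ccccc2)cc1O[Si](C(C)C)(C(C)C)C(C)C)N1C(=O)OC[C@@H]1Cc1ccccc1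
F6 | step 1 | 1,3-bis(benzyloxy)-5-bromobenzene | Brc1cc(OCc2ccccc2)cc(OCc2ccccc2)c1
F7 | step 1 | 2,4-bis(benzyloxy)-6-bromobenzaldehyde | O=Cc1c(Br)cc(OCc2ccccc2)cc1OCc1ccccc1
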